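**Plan**
Retrosynthesis cuts, in this order: the C1–O ester bond and the C11/C12 aldehydes (back to a silylated diol, then an ester); the C5–O bond (back to the 5α,6α-epoxide of a 5,7-dienoate and so to a C5=C6 alkene); C1–C10 (opens ring A); C8–C9 and C6–C7 (opens ring B); C5–C10 (acyclic triene).
Forward: a Suzuki–Miyaura coupling joins an enol triflate and an alkenylboronate to the triene, a Diels–Alder reaction with an acrylimide builds ring B, and a type 2 carbonyl-ene reaction closes ring A; oxidation-level changes, acylation and deprotection follow.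
Enabling feature: in ring A the C1 carbinol is bonded to quaternary C10, and C5 can be carried as a C5=C6 alkene that later becomes the 5α-hydroxyl, so O–C1–C10–C5=C6 is a homoallylic alcohol; quaternary C4 leaves C6 as the only hydrogen donor.
Stereochemistry: C9 from the (4R)-benzyloxazolidinone auxiliary in an endo Diels–Alder step; C10 from C9 in the ring A closure; C1 from axial hydride reduction of a C1 ketone; C5 from α-face epoxidation opposite the C10 methyl; the E alkene from p-coumaric acid.

Key step: step 11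

Notation: TBS = tert-butyldimethylsilyl. Bicyclic compounds carry drimane numbering (ring A C1–C5 and C10, ring B C5–C10, C11 on C9, C12 on C8, methyls C13/C14 on C4 and C15 on C10); all have the 10β-methyl and 9β-C11 (9αH) configuration.
Assumption: the carbonyl-ene closure is taken to give the axial 1α-alcohol because the carbonyl oxygen must reach the C6 hydrogen; C1 is oxidised in step 12 and reset in step 13, so the route does not depend on this outcome.

**Step 1**
Reactants: 1 2,2-dimethylpent-4-enoic acid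
Product: 3 3,3-dimethylhex-5-en-2-one, via dilithium gem-diolate 2 (not isolated)
Conditions: MeLi (2.2 equiv), Et2O, 0 °C to rt; inverse quench into cold water
Reagents that add atoms: methyllithium, [Li]C
Why: The lithium carboxylate adds one MeLi to give a gem-diolate that survives until hydrolysis, so the methyl ketone is released only on quench and the α-quaternary centre suppresses over-addition (methyl ketone synthesis from a carboxylic acid and MeLi).

**Step 2**
Reactants: 3 3,3-dimethylhex-5-en-2-one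
Product: 4 3,3-dimethylhexa-1,5-dien-2-yl trifluoromethanesulfonate
Conditions: KN(SiMe3)2, THF, −78 °C; PhNTf2, −78 to 0 °C
Reagents that add atoms: N-phenylbis(trifluoromethanesulfonimide), O=S(=O)(N(c1ccccc1)S(=O)(=O)C(F)(F)F)C(F)(F)F
Why: The ketone can enolise only toward its methyl group, so O-triflation of the potassium enolate should give a single 1,1-disubstituted enol triflate.

**Step 3**
Reactants: 5 but-2-yn-1-ol
Product: 6 (but-2-yn-1-yloxy)(tert-butyl)dimethylsilane
Conditions: TBSCl, imidazole, CH2Cl2, 0 °C to rt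
Reagents that add atoms: tert-butyldimethylsilyl chloride, CC(C)(C)[Si](C)(C)Cl
Why: Imidazole-mediated silylation of a primary alcohol masks the hydroxyl for the organometallic and Lewis-acid steps that follow.

**Step 4**
Reactants: 6 (but-2-yn-1-yloxy)(tert-butyl)dimethylsilane
Product: 7 tert-butyldimethyl{[(2Z)-3-(4,4,5,5-tetramethyl-1,3,2-dioxaborolan-2-yl)but-2-en-1-yl]oxy}silane
Conditions: CuCl (10 mol %), PCy3 (12 mol %), NaOt-Bu (15 mol %), B2pin2 (1.1 equiv), MeOH (2 equiv), toluene, rt
Reagents that add atoms: bis(pinacolato)diboron, CC1(C)OB(OC1(C)C)B1OC(C)(C)C(C)(C)O1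
Why: Copper-catalysed syn borylcupration of a propargylic ether followed by protonation with methanol (formal hydroboration) places boron on the alkyne carbon remote from oxygen with H and B cis, which fixes the alkene geometry needed for the diene.

**Step 5**
Reactants: 4 3,3-dimethylhexa-1,5-dien-2-yl trifluoromethanesulfonate; 7 (2Z)-alkenylboronate
Product: 8 tert-butyldimethyl{[(2E)-3,5,5-trimethyl-4-methylideneocta-2,7-dien-1-yl]oxy}silane
Conditions: PdCl2(dppf) (5 mol %), K3PO4, THF/H2O, 60 °C
Reagents that add atoms: none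
Why: Suzuki–Miyaura coupling of an alkenyl triflate with an alkenylboronate proceeds with retention at both sp2 carbons, so the C5–C10 bond forms with the CH2OTBS group trans to C5 (outside in the s-cis diene).

**Step 6**
Reactants: 9 (4R)-4-benzyl-1,3-oxazolidin-2-one; 10 acryloyl chloride
Product: 11 (4R)-4-benzyl-3-(prop-2-enoyl)-1,3-oxazolidin-2-one
Conditions: n-BuLi, THF, −78 °C; then 10, −78 to 0 °C
Reagents that add atoms: none
Why: N-Acylation of the lithiated oxazolidinone with an acid chloride is the standard entry to N-enoyl imides.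

**Step 7**
Reactants: 8 (2E)-triene silyl ether; 11 (4R)-4-benzyl-3-(prop-2-enoyl)-1,3-oxazolidin-2-one
Product: 12 (4R)-4-benzyl-3-{[(1S,2S)-2-(TBSOCH2)-3-methyl-4-(2-methylpent-4-en-2-yl)cyclohex-3-en-1-yl]carbonyl}-1,3-oxazolidin-2-one
Conditions: Et2AlCl (1.4 equiv), CH2Cl2, −78 °C
Reagents that add atoms: none
Why: In this auxiliary-controlled Diels–Alder reaction Et2AlCl chelates the s-cis acrylimide, the benzyl group blocks one face, the C9 substituent and the bulky C5 substituent of the diene direct the acyl-bearing carbon next to C9, and the endo transition state places CH2OTBS and acyl cis, which sets C9 and C8 as 2S and 1S of the cyclohexene.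

**Step 8**
Reactants: 12 Diels–Alder imide
Product: 13 methyl (1S,2S)-2-(TBSOCH2)-3-methyl-4-(2-methylpent-4-en-2-yl)cyclohex-3-ene-1-carboxylate
Conditions: MeMgBr (1.2 equiv) in MeOH (forms MeOMgBr), CH2Cl2, 0 °C
Reagents that add atoms: methanol, CO
Why: Bromomagnesium methoxide attacks the exocyclic imide carbonyl, so this mild methanolysis releases the auxiliary and gives the methyl ester without epimerising C8.

**Step 9**
Reactants: 13 methyl (1S,2S)-2-(TBSOCH2)-3-methyl-4-(2-methylpent-4-en-2-yl)cyclohex-3-ene-1-carboxylate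
Product: 15 methyl (1S,2S)-2-(TBSOCH2)-4-(5-hydroxy-2-methylpentan-2-yl)-3-methylcyclohex-3-ene-1-carboxylate, via B-alkyl-9-BBN adduct 14 (not isolated)
Conditions: 9-BBN, THF, 0 °C to rt; then NaBO3·4H2O, H2O, rt
Reagents that add atoms: sodium perborate tetrahydrate (NaBO3·4H2O), [Na+].[Na+].O[B-]1(O)OO[B-](O)(O)OO1
Why: 9-BBN hydroborates the monosubstituted alkene anti-Markovnikov and leaves the tetrasubstituted ring alkene and the ester alone, and perborate oxidises the C–B bond under near-neutral conditions (hydroboration–oxidation).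

**Step 10**
Reactants: 15 primary alcohol
Product: 16 methyl (1S,2S)-2-(TBSOCH2)-3-methyl-4-(2-methyl-5-oxopentan-2-yl)cyclohex-3-ene-1-carboxylate
Conditions: DMP, NaHCO3, CH2Cl2, 0 °C to rt
Reagents that add atoms: none
Why: Buffered Dess–Martin oxidation takes the primary alcohol to the aldehyde without touching the silyl ether, the ester or the acid-sensitive tetrasubstituted alkene.

**Step 11**
Reactants: 16 methyl (1S,2S)-2-(TBSOCH2)-3-methyl-4-(2-methyl-5-oxopentan-2-yl)cyclohex-3-ene-1-carboxylate
Product: 17 methyl 11-(TBSO)-1α-hydroxy-8αH-drim-5-en-12-oate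
Conditions: Me2AlCl (2.5 equiv), CH2Cl2, −78 to −20 °C
Reagents that add atoms: none
Why: Me2AlCl binds the aldehyde oxygen (a second equivalent is taken up by the ester), C10 of the C5=C10 alkene attacks the activated carbonyl carbon C1 while a C6 hydrogen passes to oxygen through a bicyclic chair-like array, in concert or via a short-lived tertiary C5 cation, and loss of methane from the aluminium alkoxide makes the closure irreversible; this is a Lewis-acid-promoted intramolecular carbonyl-ene reaction of type 2 (enophile tethered to the central ene carbon), the closest known class being the Me2AlCl cyclisation of 5-alkylhex-5-enals to 3-alkylidenecyclohexanols. Ring A closes as a six-membered ring, exo with respect to the carbonyl and endo with respect to the alkene, whereas bonding to C5 would be a five-membered spiro closure onto a carbon flanked by the C4 gem-dimethyl group. C10 is controlled by C9: allylic strain with the C10 methyl holds the CH2OTBS group pseudoaxial on the β face of ring B, so the tether reaches C10 from the α face and the methyl ends β, cis to C11. C1 is controlled by the transition state, in which the carbonyl oxygen must lie axial to reach the C6 hydrogen, giving the 1α-alcohol; any 1β epimer converges in step 12. The step needs site selectivity (C10 over C5), chemoselectivity (aldehyde over ester and silyl ether) and a single alkene position: ring size secures the first, the higher Lewis basicity and electrophilicity of the aldehyde at low temperature the second, and quaternary C4 and C10 the third, since only C6 can give up a hydrogen and only C5=C6 can form.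

**Step 12**
Reactants: 17 methyl 11-(TBSO)-1α-hydroxy-8αH-drim-5-en-12-oate
Product: 18 methyl 11-(TBSO)-1-oxo-8αH-drim-5-en-12-oate
Conditions: DMP, NaHCO3, CH2Cl2, rt
Reagents that add atoms: none
Why: Dess–Martin oxidation of the secondary alcohol gives a β,γ-unsaturated ketone that cannot conjugate or epimerise because C10 is quaternary, and both C1 epimers converge here.

**Step 13**
Reactants: 18 methyl 11-(TBSO)-1-oxo-8αH-drim-5-en-12-oate
Product: 19 methyl 11-(TBSO)-1β-hydroxy-8αH-drim-5-en-12-oate
Conditions: NaBH4, MeOH, 0 °C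
Reagents that add atoms: none
Why: In this substrate-controlled ketone reduction NaBH4 should deliver hydride axially from the α face, the β face being screened by the adjacent axial C10 methyl, to give the equatorial 1β-alcohol (1R) while the methyl ester survives at 0 °C.

**Step 14**
Reactants: 19 methyl 11-(TBSO)-1β-hydroxy-8αH-drim-5-en-12-oate
Product: 22 methyl 11-(TBSO)-1β-hydroxydrima-5,7-dien-12-oate, via 8α-phenylselanyl ester 20 (not isolated), via selenoxide 21 (not isolated)
Conditions: LiN(i-Pr)2 (2.3 equiv), THF, −78 °C; PhSeBr, −78 °C; then AcOH, 30 % H2O2, 0 °C to rt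
Reagents that add atoms: none
Why: α-Selenenylation of the ester enolate (the C1 alkoxide is a spectator) and oxidation to the selenoxide trigger syn elimination, which should run toward the allylic C7 hydrogen to give the conjugated 5,7-dienoate in preference to the tetrasubstituted C8=C9 isomer (selenoxide elimination).

**Step 15**
Reactants: 22 methyl 11-(TBSO)-1β-hydroxydrima-5,7-dien-12-oate
Product: 23 methyl 11-(TBSO)-5α,6α-epoxy-1β-hydroxydrim-7-en-12-oate
Conditions: mCPBA, NaHCO3, CH2Cl2, 0 °C
Reagents that add atoms: 3-chloroperoxybenzoic acid, OOC(=O)c1cccc(Cl)c1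
Why: The peracid epoxidises the electron-richer γ,δ-alkene C5=C6 and not the ester-deactivated C7=C8, and approaches from the α face opposite the axial C10 and C4β methyl groups, which sets the C5–O bond α (Prilezhaev epoxidation, same facial preference as steroidal 5,7-dienes).

**Step 16**
Reactants: 23 methyl 11-(TBSO)-5α,6α-epoxy-1β-hydroxydrim-7-en-12-oate
Product: 24 methyl 11-(TBSO)-1β,5α-dihydroxydrim-7-en-12-oate
Conditions: Pd2(dba)3·CHCl3 (cat.), n-Bu3P, HCO2H, Et3N, dioxane, rt
Reagents that add atoms: none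
Why: Zerovalent palladium opens the alkenyl epoxide at the allylic C6–O bond with inversion to a β-face π-allyl complex, formate decarboxylates to a palladium hydride, and reductive elimination puts hydrogen on the less hindered terminus C6, leaving the α C5–O bond intact and the alkene conjugated at C7=C8 (palladium-catalysed formate hydrogenolysis of γ,δ-epoxy enoates).

**Step 17**
Reactants: 24 methyl 11-(TBSO)-1β,5α-dihydroxydrim-7-en-12-oate
Product: 25 11-(TBSO)-drim-7-ene-1β,5α,12-triol
Conditions: i-Bu2AlH (excess), CH2Cl2, −78 to 0 °C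
Reagents that add atoms: none
Why: i-Bu2AlH reduces the α,β-unsaturated ester in 1,2 fashion to the allylic alcohol and leaves the silyl ether untouched.

**Step 18**
Reactants: 25 11-(TBSO)-drim-7-ene-1β,5α,12-triol
Product: 26 11,12-bis(TBSO)-drim-7-ene-1β,5α-diol
Conditions: TBSCl (1.1 equiv), imidazole, CH2Cl2, 0 °C
Reagents that add atoms: tert-butyldimethylsilyl chloride, CC(C)(C)[Si](C)(C)Cl
Why: The primary allylic hydroxyl is silylated far faster than the neopentyl-type secondary C1 hydroxyl and the tertiary C5 hydroxyl (selective silylation of a primary alcohol).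

**Step 19**
Reactants: 27 (E)-4-hydroxycinnamic acid (p-coumaric acid)
Product: 29 (E)-3-[4-(TBSO)phenyl]prop-2-enoic acid, via bis-silylated coumarate 28 (not isolated)
Conditions: TBSCl (2.5 equiv), imidazole, DMF, rt; then AcOH/THF/H2O, rt
Reagents that add atoms: tert-butyldimethylsilyl chloride, CC(C)(C)[Si](C)(C)Cl
Why: Exhaustive silylation followed by mild aqueous acid, which hydrolyses the labile silyl ester but not the aryl silyl ether, should give the phenol-protected acid with the E alkene unchanged.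

**Step 20**
Reactants: 26 11,12-bis(TBSO)-drim-7-ene-1β,5α-diol; 29 (E)-3-[4-(TBSO)phenyl]prop-2-enoic acid
Product: 31 11,12-bis(TBSO)-5α-hydroxydrim-7-en-1β-yl (E)-3-[4-(TBSO)phenyl]prop-2-enoate, via mixed trichlorobenzoic anhydride 30 (not isolated)
Conditions: 29, 2,4,6-Cl3C6H2COCl, Et3N, THF, rt; then 26, DMAP, toluene, rt to 60 °C
Reagents that add atoms: none
Why: In this Yamaguchi esterification the mixed anhydride passes the cinnamoyl group via its acylpyridinium ion to the equatorial 1β-hydroxyl with retention at C1, the tertiary C5 hydroxyl being unreactive.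

**Step 21**
Reactants: 31 tris-TBS cinnamate
Product: 32 5α,11,12-trihydroxydrim-7-en-1β-yl (E)-3-[4-(TBSO)phenyl]prop-2-enoate
Conditions: CSA (cat.), MeOH/CH2Cl2, 0 °C
Reagents that add atoms: none
Why: Acid-catalysed methanolysis removes the two primary alkyl TBS ethers much faster than the aryl TBS ether and does not affect the cinnamate ester.

**Step 22**
Reactants: 32 5α,11,12-trihydroxydrim-7-en-1β-yl (E)-3-[4-(TBSO)phenyl]prop-2-enoate
Product: 33 5α-hydroxy-11,12-dioxodrim-7-en-1β-yl (E)-3-[4-(TBSO)phenyl]prop-2-enoate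
Conditions: (COCl)2, DMSO, CH2Cl2, −78 °C; Et3N, −78 to 0 °C
Reagents that add atoms: none
Why: Swern oxidation activates both primary hydroxyls as alkoxysulfonium ions before base is added, so the 1,4-diol should go to the dialdehyde without lactol or lactone formation, the cold amine step limits epimerisation at C9, and the tertiary hydroxyl is inert.

**Step 23**
Reactants: 33 5α-hydroxy-11,12-dioxodrim-7-en-1β-yl (E)-3-[4-(TBSO)phenyl]prop-2-enoate
Product: 34 5α-hydroxy-11,12-dioxodrim-7-en-1β-yl (E)-3-(4-hydroxyphenyl)prop-2-enoate (target, CNP0323926.1)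
Conditions: n-Bu4NF, AcOH (1:1), THF, 0 °C
Reagents that add atoms: none
Why: Fluoride cleaves the aryl silyl ether rapidly, and acetic acid buffering keeps the medium non-basic so that the C9 aldehyde should not epimerise and the cinnamate is not cleaved (fluoride desilylation).

**Compound list**
1 | 2,2-dimethylpent-4-enoic acid | C=CCC(C)(C)C(=O)O | starting material
2 | dilithium 3,3-dimethylhex-5-ene-2,2-diolate | [Li]OC(C)(O[Li])C(C)(C)CC=C | intermediate
3 | 3,3-dimethylhex-5-en-2-one | C=CCC(C)(C)C(C)=O | intermediate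
4 | 3,3-dimethylhexa-1,5-dien-2-yl trifluoromethanesulfonate | C=CCC(C)(C)C(=C)OS(=O)(=O)C(F)(F)F | intermediate
5 | but-2-yn-1-ol | CC#CCO | starting material
6 | (but-2-yn-1-yloxy)(tert-butyl)dimethylsilane | CC#CCO[Si](C)(C)C(C)(C)C | intermediate
7 | tert-butyldimethyl{[(2Z)-3-(4,4,5,5-tetramethyl-1,3,2-dioxaborolan-2-yl)but-2-en-1-yl]oxy}silane | C/C(B1OC(C)(C)C(C)(C)O1)=C\CO[Si](C)(C)C(C)(C)C | intermediate
8 | tert-butyldimethyl{[(2E)-3,5,5-trimethyl-4-methylideneocta-2,7-dien-1-yl]oxy}silane | C=CCC(C)(C)C(=C)/C(C)=C/CO[Si](C)(C)C(C)(C)C | intermediate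
9 | (4R)-4-benzyl-1,3-oxazolidin-2-one | O=C1N[C@H](Cc2ccccc2)CO1 | starting material
10 | acryloyl chloride | C=CC(=O)Cl | starting material
11 | (4R)-4-benzyl-3-(prop-2-enoyl)-1,3-oxazolidin-2-one | C=CC(=O)N1[C@H](Cc2ccccc2)COC1=O | intermediate
12 | (4R)-4-benzyl-3-{[(1S,2S)-2-{[(tert-butyldimethylsilyl)oxy]methyl}-3-methyl-4-(2-methylpent-4-en-2-yl)cyclohex-3-en-1-yl]carbonyl}-1,3-oxazolidin-2-one | C=CCC(C)(C)C1=C(C)[C@@H](CO[Si](C)(C)C(C)(C)C)[C@@H](C(=O)N2[C@H](Cc3ccccc3)COC2=O)CC1 | intermediate
13 | methyl (1S,2S)-2-{[(tert-butyldimethylsilyl)oxy]methyl}-3-methyl-4-(2-methylpent-4-en-2-yl)cyclohex-3-ene-1-carboxylate | C=CCC(C)(C)C1=C(C)[C@@H](CO[Si](C)(C)C(C)(C)C)[C@@H](C(=O)OC)CC1 | intermediate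
14 | methyl (1S,2S)-4-[5-(9-borabicyclo[3.3.1]nonan-9-yl)-2-methylpentan-2-yl]-2-{[(tert-butyldimethylsilyl)oxy]methyl}-3-methylcyclohex-3-ene-1-carboxylate | CC(C)(CCCB1C2CCCC1CCC2)C1=C(C)[C@@H](CO[Si](C)(C)C(C)(C)C)[C@@H](C(=O)OC)CC1 | intermediate
15 | methyl (1S,2S)-2-{[(tert-butyldimethylsilyl)oxy]methyl}-4-(5-hydroxy-2-methylpentan-2-yl)-3-methylcyclohex-3-ene-1-carboxylate | OCCCC(C)(C)C1=C(C)[C@@H](CO[Si](C)(C)C(C)(C)C)[C@@H](C(=O)OC)CC1 | intermediate
16 | methyl (1S,2S)-2-{[(tert-butyldimethylsilyl)oxy]methyl}-3-methyl-4-(2-methyl-5-oxopentan-2-yl)cyclohex-3-ene-1-carboxylate | O=CCCC(C)(C)C1=C(C)[C@@H](CO[Si](C)(C)C(C)(C)C)[C@@H](C(=O)OC)CC1 | intermediate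
17 | methyl 11-[(tert-butyldimethylsilyl)oxy]-1α-hydroxy-8αH-drim-5-en-12-oate | CC1(C)CC[C@H](O)[C@]2(C)[C@@H](CO[Si](C)(C)C(C)(C)C)[C@@H](C(=O)OC)CC=C12 | intermediate
18 | methyl 11-[(tert-butyldimethylsilyl)oxy]-1-oxo-8αH-drim-5-en-12-oate | CC1(C)CCC(=O)[C@]2(C)[C@@H](CO[Si](C)(C)C(C)(C)C)[C@@H](C(=O)OC)CC=C12 | intermediate
19 | methyl 11-[(tert-butyldimethylsilyl)oxy]-1β-hydroxy-8αH-drim-5-en-12-oate | CC1(C)CC[C@@H](O)[C@]2(C)[C@@H](CO[Si](C)(C)C(C)(C)C)[C@@H](C(=O)OC)CC=C12 | intermediate
20 | methyl 11-[(tert-butyldimethylsilyl)oxy]-1β-hydroxy-8α-(phenylselanyl)drim-5-en-12-oate | CC1(C)CC[C@@H](O)[C@]2(C)[C@@H](CO[Si](C)(C)C(C)(C)C)[C@@]([Se]c3ccccc3)(C(=O)OC)CC=C12 | intermediate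
21 | methyl 11-[(tert-butyldimethylsilyl)oxy]-1β-hydroxy-8α-(phenylseleninyl)drim-5-en-12-oate | CC1(C)CC[C@@H](O)[C@]2(C)[C@@H](CO[Si](C)(C)C(C)(C)C)[C@@]([Se](=O)c3ccccc3)(C(=O)OC)CC=C12 | intermediate
22 | methyl 11-[(tert-butyldimethylsilyl)oxy]-1β-hydroxydrima-5,7-dien-12-oate | CC1(C)CC[C@@H](O)[C@]2(C)[C@@H](CO[Si](C)(C)C(C)(C)C)C(C(=O)OC)=CC=C12 | intermediate
23 | methyl 11-[(tert-butyldimethylsilyl)oxy]-5α,6α-epoxy-1β-hydroxydrim-7-en-12-oate | CC1(C)CC[C@@H](O)[C@]2(C)[C@@H](CO[Si](C)(C)C(C)(C)C)C(C(=O)OC)=C[C@@H]3O[C@]123 | intermediate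
24 | methyl 11-[(tert-butyldimethylsilyl)oxy]-1β,5α-dihydroxydrim-7-en-12-oate | CC1(C)CC[C@@H](O)[C@]2(C)[C@@H](CO[Si](C)(C)C(C)(C)C)C(C(=O)OC)=CC[C@@]12O | intermediate
25 | 11-[(tert-butyldimethylsilyl)oxy]drim-7-ene-1β,5α,12-triol | CC1(C)CC[C@@H](O)[C@]2(C)[C@@H](CO[Si](C)(C)C(C)(C)C)C(CO)=CC[C@@]12O | intermediate
26 | 11,12-bis[(tert-butyldimethylsilyl)oxy]drim-7-ene-1β,5α-diol | CC1(C)CC[C@@H](O)[C@]2(C)[C@@H](CO[Si](C)(C)C(C)(C)C)C(CO[Si](C)(C)C(C)(C)C)=CC[C@@]12O | intermediate
27 | (E)-3-(4-hydroxyphenyl)prop-2-enoic acid (p-coumaric acid) | OC(=O)/C=C/c1ccc(O)cc1 | starting material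
28 | tert-butyldimethylsilyl (E)-3-{4-[(tert-butyldimethylsilyl)oxy]phenyl}prop-2-enoate | CC(C)(C)[Si](C)(C)OC(=O)/C=C/c1ccc(O[Si](C)(C)C(C)(C)C)cc1 | intermediate
29 | (E)-3-{4-[(tert-butyldimethylsilyl)oxy]phenyl}prop-2-enoic acid | OC(=O)/C=C/c1ccc(O[Si](C)(C)C(C)(C)C)cc1 | intermediate
30 | (E)-3-{4-[(tert-butyldimethylsilyl)oxy]phenyl}prop-2-enoic 2,4,6-trichlorobenzoic anhydride | O=C(OC(=O)c1c(Cl)cc(Cl)cc1Cl)/C=C/c1ccc(O[Si](C)(C)C(C)(C)C)cc1 | intermediate
31 | 11,12-bis[(tert-butyldimethylsilyl)oxy]-5α-hydroxydrim-7-en-1β-yl (E)-3-{4-[(tert-butyldimethylsilyl)oxy]phenyl}prop-2-enoate | CC1(C)CC[C@@H](OC(=O)/C=C/c2ccc(O[Si](C)(C)C(C)(C)C)cc2)[C@]2(C)[C@@H](CO[Si](C)(C)C(C)(C)C)C(CO[Si](C)(C)C(C)(C)C)=CC[C@@]12O | intermediate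
32 | 5α,11,12-trihydroxydrim-7-en-1β-yl (E)-3-{4-[(tert-butyldimethylsilyl)oxy]phenyl}prop-2-enoate | CC1(C)CC[C@@H](OC(=O)/C=C/c2ccc(O[Si](C)(C)C(C)(C)C)cc2)[C@]2(C)[C@@H](CO)C(CO)=CC[C@@]12O | intermediate
33 | 5α-hydroxy-11,12-dioxodrim-7-en-1β-yl (E)-3-{4-[(tert-butyldimethylsilyl)oxy]phenyl}prop-2-enoate | CC1(C)CC[C@@H](OC(=O)/C=C/c2ccc(O[Si](C)(C)C(C)(C)C)cc2)[C@]2(C)[C@@H](C=O)C(C=O)=CC[C@@]12O | intermediate
34 | 5α-hydroxy-11,12-dioxodrim-7-en-1β-yl (E)-3-(4-hydroxyphenyl)prop-2-enoate, (1R,5R,9R,10S) in drimane numbering | CC1(C)CC[C@@H](OC(=O)/C=C/c2ccc(O)cc2)[C@]2(C)[C@@H](C=O)C(C=O)=CC[C@@]12O | target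

**Step count and risks**
Total steps: 23. Longest linear sequence: 19 steps (1, 2, 5, 7–18, 20–23).

Steps most likely to fail:

1. Step 11. The activated aldehyde may fail to bond to the hindered tetrasubstituted alkene, so that methyl transfer from aluminium to the aldehyde, chloride capture of the C5 cation or methyl migration from C4 competes with proton loss. The fallback makes the same C1–C10 bond at the acyl oxidation level. It sets out from 16: Pinnick oxidation (NaClO2, NaH2PO4, 2-methylbut-2-ene, t-BuOH/H2O) should give methyl (1S,2S)-4-(4-carboxy-2-methylbutan-2-yl)-2-(TBSOCH2)-3-methylcyclohex-3-ene-1-carboxylate F1. Treatment with (COCl)2 and catalytic DMF converts it into methyl (1S,2S)-4-(5-chloro-2-methyl-5-oxopentan-2-yl)-2-(TBSOCH2)-3-methylcyclohex-3-ene-1-carboxylate F2. SnCl4 in CH2Cl2 at −78 °C then effects intramolecular acylation of the alkene at C10, anti to the C9 substituent, with loss of a C6 proton. This comes back to the route at ketone 18 and makes step 12 unnecessary.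

2. Step 7. The 2,3-disubstituted diene may resist the s-cis conformation and react slowly, the C10 methyl may erode regiocontrol, or the stoichiometric aluminium Lewis acid may ionise the allylic silyl ether. The fallback moves asymmetric induction from the auxiliary to a catalyst. It sets out from 8: cycloaddition with 2,2,2-trifluoroethyl acrylate under a triflimide-activated chiral oxazaborolidinium catalyst (the enantiomer that delivers the 1S,2S adduct) in CH2Cl2 at low temperature should give 2,2,2-trifluoroethyl (1S,2S)-2-(TBSOCH2)-3-methyl-4-(2-methylpent-4-en-2-yl)cyclohex-3-ene-1-carboxylate F3. Transesterification with K2CO3 in MeOH comes back to the route at 13.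

3. Step 16. Approach of palladium to the β face may be blocked by the C10 methyl, hydride may be delivered to the wrong allyl terminus, or β-hydride elimination to a dienol may take over. The fallback opens the epoxide by electron transfer. It sets out from 23: SmI2 in THF/MeOH at −78 °C should reduce the γ,δ-epoxy enoate to methyl 11-(TBSO)-1β,5α-dihydroxy-8αH-drim-6-en-12-oate F4 (C5–O bond retained; either C8 epimer serves). DBU in CH2Cl2 then moves the alkene into conjugation and comes back to the route at 24.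

**Further compounds**
F1 | step 11 | methyl (1S,2S)-4-(4-carboxy-2-methylbutan-2-yl)-2-{[(tert-butyldimethylsilyl)oxy]methyl}-3-methylcyclohex-3-ene-1-carboxylate | OC(=O)CCC(C)(C)C1=C(C)[C@@H](CO[Si](C)(C)C(C)(C)C)[C@@H](C(=O)OC)CC1
F2 | step 11 | methyl (1S,2S)-4-(5-chloro-2-methyl-5-oxopentan-2-yl)-2-{[(tert-butyldimethylsilyl)oxy]methyl}-3-methylcyclohex-3-ene-1-carboxylate | ClC(=O)CCC(C)(C)C1=C(C)[C@@H](CO[Si](C)(C)C(C)(C)C)[C@@H](C(=O)OC)CC1
F3 | step 7 | 2,2,2-trifluoroethyl (1S,2S)-2-{[(tert-butyldimethylsilyl)oxy]methyl}-3-methyl-4-(2-methylpent-4-en-2-yl)cyclohex-3-ene-1-carboxylate | C=CCC(C)(C)C1=C(C)[C@@H](CO[Si](C)(C)C(C)(C)C)[C@@H](C(=O)OCC(F)(F)F)CC1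
F4 | step 16 | methyl 11-[(tert-butyldimethylsilyl)oxy]-1β,5α-dihydroxy-8αH-drim-6-en-12-oate | CC1(C)CC[C@@H](O)[C@]2(C)[C@@H](CO[Si](C)(C)C(C)(C)C)[C@@H](C(=O)OC)C=C[C@@]12O
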